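Two rate constants, one for the left-handed substrate and one for the right-handed substrate, differ on a single-handed catalyst, and their ratio is the quantity I carry through these flasks.

| setting | cedar | autumn | winter |
|---|---|---|---|
| left-handed substrate | 0.50 M | 0.50 M | 0.50 M |
| right-handed substrate | 0.50 M | 0.50 M | 0.50 M |
| partner | 1.5 M | 1.50 M | 1.00 M |
| protic impurity | 0.10 M | 0.100 M | 0.100 M |
| precatalyst | 15 mM | 10 mM | 10 mM |
| remark | run made earlier |  |  |
| time |  | 50 h | 50 h |

cedar run (percent of the left-handed substrate and right-handed substrate together charged)

| time / h | left-handed product / % | right-handed product / % |
|---|---|---|
| 1.33 | 0 | 0 |
| 2.00 | 0 | 0 |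
| 3.00 | 0.4 | 2.4 |
| 5.00 | 3.7 | 1.3 |
| 8.00 | 4.7 | 2.4 |
| 12.0 | 10.0 | 3.1 |
| 20.0 | 20.3 | 8.1 |

(readings scatter by 1 percentage point)

- catalyst is single-handed; left-handed substrate and right-handed substrate are mirror images of each other, charged as a racemate, each of them at the stated concentration
- the analysis behind the earlier runs scatters by 1 percentage point, standard deviation
- an excess is the difference of the two amounts in percent of their sum
- an excess is below zero if the other one leads
- no earlier run changes the charge of precatalyst; that part of a forecast is a guess

- which of the two ends with the higher excess of left-handed product over right-handed product in the product ("neither" if they lie within 2 percentage points) (autumn / winter / neither)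
- excess of left-handed product over right-handed product in the product at the end, autumn
- excess of left-handed product over right-handed product in the product at the end, winter

Suppose each substrate is consumed at its own constant times its own concentration, times a factor for catalyst and partner that both substrates share, however that factor moves in time. Dividing one rate by the other removes the time and the shared factor. Call c(left-handed substrate) over its charge the left rest, and c(right-handed substrate) over its charge the right rest. Then the logarithm of the left rest is a fixed multiple of the logarithm of the right rest.

Cedar at 20.0 h holds 20.3% of left-handed product and 8.1% of right-handed product. The two substrates were charged equally, so the rests read 59.4% and 83.8%. Their logarithms give 2.95, the selectivity factor: the ratio of the two constants, read as the logarithm of the left rest over that of the right rest. It is a reading, and one scatter on the right-handed product alone moves it to 2.59 or 3.40.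

With that factor held, the excess depends on how far a flask has gone. Cedar's last reading gives an excess of 43.0%. Squaring both rests, which keeps the ratio of their logarithms, gives an excess of 37.0%, which is lower. Winter carries less partner than autumn. If partner speeds both rates, which cedar cannot test, winter goes less far, and I reckon its excess the higher.

The forecast is 39% for autumn and 43% for winter, so it has winter ending higher, on the ground that “Lower conversion preserves selectivity”.

Autumn ends at 27.9% and winter at 34.5%, so winter leads, and both lie below the forecast. Autumn has reacted 55.5% of the two substrates together, more than the 34.0% in winter.

    partner + catalyst + left-handed substrate → catalyst + left-handed product (k = 0.00162 M⁻² s⁻¹)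
    partner + catalyst + right-handed substrate → catalyst + right-handed product (k = 6.68 × 10⁻⁴ M⁻² s⁻¹)
    partner + precatalyst → catalyst + spent reagent (k = 5.04 × 10⁻⁶ M⁻¹ s⁻¹)
    partner → decomposition product (k = 2.70 × 10⁻⁸ s⁻¹)
    partner + protic impurity → quenched reagent (k = 5.41 × 10⁻⁵ M⁻¹ s⁻¹)

Autumn keeps 60% of its right-handed substrate, and 2.95 turns that into a left rest of 22.2% and an excess of 32.1%, against the 27.9% found. The flask like winter but with 1.7 M of partner keeps 53% of its right-handed substrate, for which 2.95 gives an excess of 28.6%, and the excess found there is 25.2%.

The data stem from a simulated flask with made-up constants; noise was put on by code.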